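At early times L appears at much the same initial rate in the earlier closed-flask runs: by 0.200 h the summer run with 2 mM of Z holds 10.6% of the charge, midnight with 1.3 mM holds 11.6%, and dusk with 3 mM holds 10.2%, with a scatter of 1 percentage point.

| flask | Q | Z | remark | time |
|---|---|---|---|---|
| summer | 10 mM | 2 mM | run made earlier |  |
| midnight | 10 mM | 1.3 mM | run made earlier |  |
| dusk | 10 mM | 3 mM | run made earlier |  |
| birch | 10 mM | 2.00 mM | a single well-mixed tank run continuously and read at steady state, 4.0 h in it on average |  |
| ash | 10 mM | 2.00 mM | plug flow through a tube for 4.0 h, no back-mixing | 4.0 h |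
| alder | 10 mM | 2.00 mM | a closed flask charged with all of it at once and left for 4.0 h | 4.0 h |
| larch | 10 mM (fed, over 3.20 h) | 2.00 mM | a stirred flask in which Q is dosed at a steady rate over 3.20 h without added volume, worked up at 4.0 h | 4.0 h |

| run | time / h | L / % |
|---|---|---|
| summer | 0.200 | 10.6 |
| summer | 0.333 | 15.2 |
| summer | 0.667 | 21.5 |
| summer | 1.33 | 25.0 |
| summer | 2.50 | 25.4 |
| midnight | 0.200 | 11.6 |
| midnight | 0.333 | 15.1 |
| midnight | 0.667 | 21.5 |
| midnight | 1.33 | 24.6 |
| midnight | 2.50 | 25.1 |
| dusk | 0.200 | 10.2 |
| dusk | 0.333 | 12.9 |
| dusk | 0.667 | 20.9 |
| dusk | 1.33 | 22.6 |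
| dusk | 2.50 | 21.3 |

(scatter of a reading: 1 percentage point)

- the stated concentrations are those of everything mixed, before any reaction; amounts are the same in each set-up
- the feed brings no volume worth counting
- the earlier runs were made in a closed, stirred flask

- the set-up with the highest amount of L at the outlet or at the end, in percent of the Q put in ("none" if the first two lie within 2 percentage points) (birch / ash / alder / larch / none)
- amount of L at the outlet or at the end, in percent of the Q put in, birch
- amount of L at the outlet or at the end, in percent of the Q put in, ash
- amount of L at the outlet or at the end, in percent of the Q put in, alder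
- amount of L at the outlet or at the end, in percent of the Q put in, larch

These numbers do not seem to go together. The summer initial rate, kept up, reaches the charge in 1.89 h, yet the readings of that run level off near a quarter of it. Its Z is 20.0% of the Q, while the last reading leaves 74.6% of the Q not shown as L, so Z taken mole for mole covers less than the gap.

So we let Z remove its own amount of Q and freeze what is left. The last readings, pooled, give 30.3%; this is the L share, plateau L over the Q that Z has not taken. Run by run it reads from 28.9% to 31.8%. The summer readings lie flat within their scatter by 2.50 h, and 4.0 h is longer, so for ash, alder and larch we reckon 24.2%, for the tank birch somewhat less, and no clear winner.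

The forecast, holding that “yield depends only on residence time”, gave 23.3% for birch, 25.3% for ash, 25.3% for alder and 25.2% for larch, with none as best, so its alder stands above our figure.

The flasks give 21.8% in birch, 22.8% in ash, 22.8% in alder and 23.0% in larch, so the best is none.

    Q + Z → X (k = 176 M⁻¹ h⁻¹)
    L ⇌ E (K = 0.800, k = 0.790 h⁻¹)
    Q ⇌ L (K = 0.682, k = 0.719 h⁻¹)
    E ⇌ D (K = 0.363, k = 1.29 h⁻¹)

Our alder figure stood 1.4 points high. At 4.00 h alder holds 34.7% of its Q beside its L, and 19.3% as X, with Z, the limiting reagent of that step, down to 3.49% of its own charge. In larch, one part of what holds L down is the back reaction of L to Q: without it larch gives 38.3% instead of 23.0%. Applied to the Q not held as X, the L share gives 17.9% for the neighbour flask, larch with 5.0 mM of Z, which in fact gives 16.9%.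

Readings and results were computed with constants of no real substance; noise was put on by code.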